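Readings and results are simulated with constants of no real substance; scatter was added.

The constants of the proposed steps are unknown, so the forecast for this flask must come from its own readings and one warmer run. The proposed steps are: starting material gives intermediate, free catalyst turns intermediate into product, starting material meets protic impurity to give quenched substrate, and free catalyst meets product to give spent catalyst.

| setting | spring | summer | flask |
|---|---|---|---|
| starting material | 1.5 M | 1.5 M | 1.5 M |
| protic impurity | 0.15 M | 0.15 M | 0.150 M |
| free catalyst | 38 mM | 38 mM | 38 mM |
| temperature | 5 °C | 11 °C | 5 °C |
| remark | the very flask that is asked about, followed so far | run made earlier |  |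
| time |  |  | 3.0 h |

- spring (time / min: product / %, starting material / %): 8.00: 17.0, 64.4; 15.0: 32.9, 46.2; 25.0: 48.6, 28.6; 40.0: 59.4, 14.7; 60.0: 64.2, 6.1; 120: 65.8, 0.9
- summer (time / min: product / %, starting material / %): 8.00: 32.2, 42.8; 15.0: 52.7, 21.2; 25.0: 64.2, 9.2; 40.0: 68.8, 2.2; 60.0: 69.6, 0; 120: 69.6, 0.3

(standard deviation of a reading: 0.5 percentage points)

- grey: at 3.0 h add free catalyst, 100% of the amount charged, then wait 1.5 h
- teal: at 3.0 h raise the temperature by 25 K, then wait 1.5 h
- ochre: at 3.0 h take out 90% of the product then present, then wait 1.5 h
- blue: change nothing and wait 1.5 h more

- removed product is counted in
- the numbers in the tables scatter with a standard deviation of 0.5 percentage points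
- steps that have been proposed: free catalyst + product -> spent catalyst; starting material -> intermediate; starting material + protic impurity -> quenched substrate; free catalyst + intermediate -> free catalyst + product
- additions bring no volume worth counting

- product, in percent of the starting material first charged, at 3.0 h
- which option adds most product ("none" when 2 percentage points or less is all one gets) (grey / teal / ochre / blue / none)
- product present, with what was taken out counted in, in percent of the starting material first charged, after teal
- product present, with what was taken out counted in, in percent of the starting material first charged, after ochre

The reckoning that follows is my own. Take the charge as one and subtract product, starting material, the impurity's charge as a fraction of the starting material (taken as wholly quenched) and the catalyst's charge likewise (each spent catalyst holding one product). At the last spring reading this leaves 20.8%, the stranded share: intermediate waiting for working catalyst, the yield lost to catalyst poisoning.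

Waiting: the spring readings halve starting material every 15.3 min, so 3.0 h holds 11.8 half-lives and leaves about 0.0286% of the charge as starting material. Further product would then have to come from the stranded share, and the summer flask, with 17.6% stranded, reads product 69.6% at 60.0 min and 69.6% at 120 min. I take the catalyst of the spring flask to have stopped working in the same way, so I put that flask at 65.8% now, and I expect blue to add nothing.

Heating: in the proposed steps intermediate becomes product through free catalyst, so with the catalyst stopped I expect teal to stay at that figure.

Taking out product: the removed part is counted in, and on the same judgement no working catalyst remains to be spared, so I expect ochre to stay there too.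

Adding catalyst: a fresh charge meets the stranded share but pays one product per catalyst, which puts my estimate of the ceiling for grey at 18 percentage points, against the margin of 2 points.

The forecast gives 65.9% now, 65.9% after teal, 65.9% after ochre and grey as best, with about 20 points from fresh catalyst where my estimated ceiling is 18 points. Its ground is that “the catalyst is effectively gone, so waiting, heating or removing product gives nothing”.

The flask gives 66.2% now, 66.2% after teal, 66.2% after ochre, and grey as best with 17 points gained.

    free catalyst + product → spent catalyst (k = 0.0860 L mol⁻¹ min⁻¹, Ea = 47.0 kJ mol⁻¹)
    starting material → intermediate (k = 0.0450 min⁻¹, Ea = 79.0 kJ mol⁻¹)
    starting material + protic impurity → quenched substrate (k = 0.140 L mol⁻¹ min⁻¹, Ea = 68.0 kJ mol⁻¹)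
    free catalyst + intermediate → free catalyst + product (k = 6.00 L mol⁻¹ min⁻¹, Ea = 43.0 kJ mol⁻¹)
    (constants at 5 °C)

In the flask at 180 min free catalyst stands at 0% of its charge and intermediate at 21.4%, beside the stranded share of 20.8%, and grey's gain of 17 points is smaller than the estimated ceiling of 18 points. In the repeat at 20 °C, product 73.9% and starting material 0% give a stranded share of 13.6%, and that flask ends with 14.0% intermediate.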